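**Retrosynthetic overview**
- The target comes from its tetramethyl ether by one final BBr3 step that frees all four phenols with the ester already in place.
- Key disconnection: the aryl–undecyl bond ortho to the ester. Undecyl Grignard replaces one of the two equivalent ortho-OMe groups of a 2,4,6-trimethoxybenzoate (chelation-driven addition–elimination through a dearomatised adduct), so the symmetric acid ring is differentiated on the chiral ester itself.
- The trimethoxybenzoate is cut at the aryl–C(=O) bond: lithiated 1,3,5-trimethoxybenzene (a commodity arene) plus the imidazole-1-carboxylate of the chiral alcohol (retention).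
- The chiral alcohol comes from (R)-2-propyloxirane and a 6-(3,5-dimethoxyphenyl)hexyl Grignard, itself from 3,5-dimethoxyphenyl Grignard and 1-bromo-6-chlorohexane.
- No ring is formed: both benzene rings are bought intact and only substituted.

Assumption: (R)-2-propyloxirane is bought at ≥98% ee (hydrolytic-kinetic-resolution grade); its ee becomes the ee of the target.

**Route**

Step 1
Reactants: 1 1-bromo-3,5-dimethoxybenzene; 2 1-bromo-6-chlorohexane
Product: 4 1-(6-chlorohexyl)-3,5-dimethoxybenzene, via 3,5-dimethoxyphenylmagnesium bromide 3 (not isolated)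
Conditions: Mg, THF, 45 °C; then 2 (1.2 eq), Li2CuCl4 (3 mol%), NMP, THF, 0 °C → rt
Reagents that add atoms: none
Why: Kochi-type copper-catalysed sp2–sp3 Grignard cross-coupling, in which aryl Grignard 3 displaces the primary bromide of 2 much faster than the chloride, so the chloro end survives as the handle for step 2 and no statistical mixture arises.

Step 2
Reactants: 4 1-(6-chlorohexyl)-3,5-dimethoxybenzene; 5 (R)-2-propyloxirane
Product: 8 (R)-11-(3,5-dimethoxyphenyl)undecan-4-yl 1H-imidazole-1-carboxylate, via 6-arylhexylmagnesium chloride 6 (not isolated), via chloromagnesium (R)-alkoxide 7 (not isolated)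
Conditions: Mg, THF, reflux; CuI (10 mol%), 5 (1.05 eq), −30 → 0 °C; then CDI (1.5 eq), 0 °C → rt; aq. work-up
Reagents that add atoms: 1,1'-carbonyldiimidazole (CDI), O=C(n1ccnc1)n1ccnc1
Why: Copper-catalysed SN2 opening of a terminal epoxide by a primary alkyl Grignard occurs only at the CH2 terminus, so the C–O bond of the stereocentre is never broken and (R)-5 gives (R)-alkoxide 7 with full retention, which CDI then O-acylates in the same flask (carbonyl-imidazole transfer) to the bench-stable imidazole carboxylate.

Step 3
Reactants: 9 1,3,5-trimethoxybenzene; 8 (R)-11-(3,5-dimethoxyphenyl)undecan-4-yl 1H-imidazole-1-carboxylate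
Product: 11 (R)-11-(3,5-dimethoxyphenyl)undecan-4-yl 2,4,6-trimethoxybenzoate, via 2,4,6-trimethoxyphenyllithium 10 (not isolated)
Conditions: 9 (1.3 eq), n-BuLi (1.25 eq), THF, 0 °C → rt, 1 h; then 8, −78 °C → rt; aq. work-up
Reagents that add atoms: none
Why: Directed ortho-lithiation of 1,3,5-trimethoxybenzene between two OMe groups followed by nucleophilic acyl substitution of the aryllithium on an alkyl imidazole-1-carboxylate (alkoxycarbonylation of an organometallic) gives the ester with the stereocentre untouched, and the doubly ortho-substituted benzoate formed is too hindered for a second addition.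

Step 4
Reactants: 11 (R)-11-(3,5-dimethoxyphenyl)undecan-4-yl 2,4,6-trimethoxybenzoate; 12 1-bromoundecane
Product: 14 (R)-11-(3,5-dimethoxyphenyl)undecan-4-yl 2,4-dimethoxy-6-undecylbenzoate, via undecylmagnesium bromide 13 (not isolated)
Conditions: 12, Mg, Et2O, reflux; then 11, 13 (2.0 eq), toluene/Et2O 3:1, 0 → 45 °C; aq. work-up
Reagents that add atoms: none
Why: Proposed new method: chelation-controlled ester-mediated SNAr (addition–elimination) in which the Grignard, bound to the carbonyl oxygen and one ortho-OMe, transfers undecyl to that OMe-bearing ring carbon through a six-membered transition state to give a dearomatised magnesium ketene-acetal σ-adduct that expels MeOMgBr and re-aromatises; the two ortho-OMe groups are equivalent so either gives 14, carbonyl attack is blocked by the two ortho substituents plus the branched O-alkyl group, and a second displacement is slowed once the new alkyl group twists the ester out of conjugation; the closest known reactions are the Grignard displacement of ortho-methoxy groups in hindered 2-methoxybenzoate and 1-alkoxy-2-naphthoate esters and in o-methoxyaryl oxazolines (Meyers).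

Step 5
Reactants: 14 (R)-11-(3,5-dimethoxyphenyl)undecan-4-yl 2,4-dimethoxy-6-undecylbenzoate
Product: 15 (R)-11-(3,5-dihydroxyphenyl)undecan-4-yl 2,4-dihydroxy-6-undecylbenzoate
Conditions: BBr3 (8 eq), CH2Cl2, −78 → 0 °C; H2O
Reagents that add atoms: none
Why: Lewis-acid O-demethylation (BBr3 ether cleavage) removes the four aryl methyl groups, the one ortho to the ester first through chelation, while a hindered secondary alkyl 2-hydroxybenzoate of this kind tolerates BBr3 at or below 0 °C, so the ester and its (R) C–O bond are not touched.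

**Compound list**
1 | 1-bromo-3,5-dimethoxybenzene | COc1cc(Br)cc(OC)c1 | starting material
2 | 1-bromo-6-chlorohexane | ClCCCCCCBr | starting material
3 | 3,5-dimethoxyphenylmagnesium bromide | COc1cc([Mg]Br)cc(OC)c1 | intermediate
4 | 1-(6-chlorohexyl)-3,5-dimethoxybenzene | COc1cc(CCCCCCCl)cc(OC)c1 | intermediate
5 | (R)-2-propyloxirane [(R)-1,2-epoxypentane] | CCC[C@@H]1CO1 | starting material
6 | [6-(3,5-dimethoxyphenyl)hexyl]magnesium chloride | COc1cc(CCCCCC[Mg]Cl)cc(OC)c1 | intermediate
7 | chloromagnesium (R)-11-(3,5-dimethoxyphenyl)undecan-4-olate | CCC[C@@H](O[Mg]Cl)CCCCCCCc1cc(OC)cc(OC)c1 | intermediate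
8 | (R)-11-(3,5-dimethoxyphenyl)undecan-4-yl 1H-imidazole-1-carboxylate | CCC[C@@H](OC(=O)n1ccnc1)CCCCCCCc1cc(OC)cc(OC)c1 | intermediate
9 | 1,3,5-trimethoxybenzene | COc1cc(OC)cc(OC)c1 | starting material
10 | 2,4,6-trimethoxyphenyllithium | [Li]c1c(OC)cc(OC)cc1OC | intermediate
11 | (R)-11-(3,5-dimethoxyphenyl)undecan-4-yl 2,4,6-trimethoxybenzoate | CCC[C@@H](OC(=O)c1c(OC)cc(OC)cc1OC)CCCCCCCc1cc(OC)cc(OC)c1 | intermediate
12 | 1-bromoundecane | CCCCCCCCCCCBr | starting material
13 | undecylmagnesium bromide | CCCCCCCCCCC[Mg]Br | intermediate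
14 | (R)-11-(3,5-dimethoxyphenyl)undecan-4-yl 2,4-dimethoxy-6-undecylbenzoate | CCCCCCCCCCCc1cc(OC)cc(OC)c1C(=O)O[C@H](CCC)CCCCCCCc1cc(OC)cc(OC)c1 | intermediate
15 | (R)-11-(3,5-dihydroxyphenyl)undecan-4-yl 2,4-dihydroxy-6-undecylbenzoate (CNP0146287.1) | CCCCCCCCCCCc1cc(O)cc(O)c1C(=O)O[C@H](CCC)CCCCCCCc1cc(O)cc(O)c1 | target

**Step count and risks**

Total step count: 5. Longest linear sequence: 5 steps (1 → 4 → 8 → 11 → 14 → 15); 9 and 12 enter at steps 3 and 4.

Steps most likely to fail:

Step 4 (desymmetrising displacement of OMe). The ring is electron-rich and the ester is twisted, so the Grignard may not add, may displace both ortho-OMe groups, or may attack the carbonyl. The fallback sets out from alkoxide 7 (the flask of step 2 before CDI is added) and comes back at 14, building the undecyl chain from a benzylic carbon instead. Commercial 2,4-dimethoxy-6-methylbenzoic acid is converted with oxalyl chloride and catalytic DMF in CH2Cl2 into 2,4-dimethoxy-6-methylbenzoyl chloride F1. F1 acylates alkoxide 7 (THF, 0 °C → rt) to give (R)-11-(3,5-dimethoxyphenyl)undecan-4-yl 2,4-dimethoxy-6-methylbenzoate F2. LDA in THF at −78 °C removes a proton from the ortho-methyl group (lateral lithiation) to give the ester-stabilised benzylic lithium compound F3. F3 is alkylated with 1-iododecane (DMPU, −78 → −20 °C) to give 14.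

Step 5 (global demethylation). BBr3 may also ionise the secondary alkyl–O bond of the ester, losing the alcohol half or eroding ee. The fallback frees the phenols before the ester exists and joins the halves without protecting groups. It sets out from Grignard 6 (flask of step 2) and from 1 plus 13, and comes back at 15.
- Alcohol half: 6 opens (S)-2-propyloxirane (the purchased enantiomer of 5; CuI, THF, −30 → 0 °C) and aqueous work-up gives (S)-11-(3,5-dimethoxyphenyl)undecan-4-ol F4. BBr3 in CH2Cl2 at −78 → 0 °C (the alcohol is held as its borate and returns on hydrolysis) gives (S)-5-(8-hydroxyundecyl)benzene-1,3-diol F5.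
- Acid half: Ni(dppp)Cl2-catalysed Kumada coupling of 1 with 13 gives 1,3-dimethoxy-5-undecylbenzene F6. BBr3 gives 5-undecylbenzene-1,3-diol F7. Ortho-carboxylation with methyl magnesium carbonate (DMF, 120 °C), as for olivetol to olivetolic acid, gives 2,4-dihydroxy-6-undecylbenzoic acid F8.
- Union: Mitsunobu esterification of F8 with F5 (tris(3-chlorophenyl)phosphine, DIAD, toluene, 0 °C → rt) lets the carboxylic acid react in preference to the phenols, inverts the carbinol centre from (S) to (R), and gives 15.

Step 3 (aryllithium acylation). The hindered aryllithium 10 may add sluggishly to the hindered carbonate-type electrophile 8 or give some diaryl ketone. The fallback reverses the polarity, sets out from alkoxide 7 and comes back at 11. Commercial 2,4,6-trimethoxybenzoic acid is converted with oxalyl chloride and catalytic DMF into 2,4,6-trimethoxybenzoyl chloride F9, which is added to 7 in place of CDI (THF, 0 °C → rt) to give 11 directly.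

**Further compounds**
F1 | step 4 | 2,4-dimethoxy-6-methylbenzoyl chloride | Cc1cc(OC)cc(OC)c1C(Cl)=O
F2 | step 4 | (R)-11-(3,5-dimethoxyphenyl)undecan-4-yl 2,4-dimethoxy-6-methylbenzoate | Cc1cc(OC)cc(OC)c1C(=O)O[C@H](CCC)CCCCCCCc1cc(OC)cc(OC)c1
F3 | step 4 | (R)-11-(3,5-dimethoxyphenyl)undecan-4-yl 2-(lithiomethyl)-4,6-dimethoxybenzoate | [Li]Cc1cc(OC)cc(OC)c1C(=O)O[C@H](CCC)CCCCCCCc1cc(OC)cc(OC)c1
F4 | step 5 | (S)-11-(3,5-dimethoxyphenyl)undecan-4-ol | CCC[C@H](O)CCCCCCCc1cc(OC)cc(OC)c1
F5 | step 5 | (S)-5-(8-hydroxyundecyl)benzene-1,3-diol | CCC[C@H](O)CCCCCCCc1cc(O)cc(O)c1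
F6 | step 5 | 1,3-dimethoxy-5-undecylbenzene | CCCCCCCCCCCc1cc(OC)cc(OC)c1
F7 | step 5 | 5-undecylbenzene-1,3-diol | CCCCCCCCCCCc1cc(O)cc(O)c1
F8 | step 5 | 2,4-dihydroxy-6-undecylbenzoic acid | CCCCCCCCCCCc1cc(O)cc(O)c1C(=O)O
F9 | step 3 | 2,4,6-trimethoxybenzoyl chloride | COc1cc(OC)c(C(Cl)=O)c(OC)c1
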